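**The pitfall.** Reading 1.10 equiv of D as a surplus over J is the trap: D also decays to Q by itself.

J 0.050 M; D 1.10 equiv; time 6.0 min

    J + D → E + X (k1 = 1.3 L mol⁻¹ s⁻¹)
    E ⇌ L (K2 = 5.1, k2 = 0.22 s⁻¹)
    E ⇌ Z (K3 = 2.5, k3 = 0.11 s⁻¹)
    D → Q (k4 = 0.043 s⁻¹)

- the reaction counts as stopped when no species that holds the J changes by six tenths of a point or more over the second half of the time
- run time (flask): 6.0 min

- which holds at 6.0 min: what has brought the reaction to rest, or that it has not come to rest (it is still moving / D has run out first / forward and back rates have come level / all of J has reacted)
- part of the J gone at 6.0 min
- the L standing at 6.0 min, as a percentage of the J charged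

**Bench rule.** Both ways of using D carry the concentration of D, so their ratio depends on J. They run level at J*, the concentration of J equal to the decay constant of D over the rate constant of its reaction with J: 0.0331 M. This flask starts at 1.51 times J*, so at the start J takes 60.2% of the D being used. The usual rule multiplies that share by the charge and gives 66.2% conversion. But J falls to J* at 33.8% conversion, earlier than that figure, and the share shrinks on the way.

**The balance.** Summing the split as J falls, the equivalents of D spent to remove a fraction x of J are x, plus J* over the J charged, times the natural log of J charged over J left. At x = 0.5 that costs 0.959, and at x = 0.7 it costs 1.50. The charge lies 0.263 of the way between, which gives 55.3%. So D is the limiting reagent, and its half-life by decay alone, 0.27 min, is short against 6.0 min. E relaxes with L and with Z, each step taken alone, in 2.63 s and 0.0750 min, also short, so L should hold 59.3% of the reacted J, which gives 32.8%.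

**The forecast.** It says D has run out first, with conversion 55.9% (55% to 57%) and L 33.1% (32.3% to 34%), holding that “D is lost to its own first-order decay at a rate comparable with its reaction with J”. The conversion reckoned above stands lower than the forecast's.

**The result.** The outcome for this flask at 6.0 min reads: D has run out first, with conversion 55.9% and L 33.1%. D is at 0% of its charge by 3.00 min. Left until 60.0 min, this flask reads 55.9% conversion, and at 60.0 min its L reads 33.1%. J in this flask stands at 0.0221 M at 6.00 min, below J*. The neighbour charged with 0.013 M of J starts below J*, at 0.393 of it, so the bench rule gives it 31.0%. That neighbour stops at 27.6% with D at 0%, where the balance counts 1.10 equivalents against 1.10 equiv charged, and its L stands at 16.4%.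

The constants are invented; the rest is arithmetic.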